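## Structural features

The target is an achiral isoflavone. A benzo-γ-pyranone (rings A and C, fused along C4a–C8a) carries a second benzene ring (ring B) through the C3–C1' bond. Ring A is a phloroglucinol unit with hydroxyls at C5 and C7 and a prenyl (3-methylbut-2-en-1-yl) group between them at C6. Ring B is a resorcinol unit with hydroxyls at C2' and C4' and a prenyl group between them at C3'. The target has no stereocenter; the only one that arises on the way is C3 of an isoflavanone intermediate, and it is removed again. The fragile elements are the two trisubstituted alkenes, each flanked by two phenolic oxygens: acid closes them to chromans, hydride-abstracting oxidants attack the benzylic–allylic methylenes, and hydrogenation saturates them. The real difficulty is regiochemical: the ring A prenyl must sit at C6 and not at C8, and the ring B prenyl must sit in the crowded position between two oxygens. The key step uses the C4 carbonyl carbon, which is bonded to C4a of ring A and to C3, the carbon that carries ring B. It can enter as carbon monoxide between an aryl iodide (C4a) and an alkenylboron carbon (C3), which leaves the C8a oxygen and the =CH2 terminus (future C2) placed for closure of ring C.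

## Logic of the disconnections

23 ⇒ 22. The four O–CH2 acetal bonds on the oxygens at C5, C7, C2' and C4' are cut. Free phenols next to prenyl groups would not survive the organolithium, palladium/base and oxidation steps, and one acid-labile group type allows a single final operation. The forward step must cleave four acetals without adding the freed phenols to the alkenes.

22 ⇒ 19. The C2=C3 double bond is taken back to C2–H and C3–H. A saturated C2 is what a conjugate addition of the ring oxygen delivers. The forward dehydrogenation must not touch the two benzylic–allylic methylenes; the C3 stereocenter of 19 is irrelevant.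

19 ⇒ 18 ⇒ 17. The O1–C2 bond is cut (retro-oxa-Michael), then the O–Si bond. This opens ring C to an acyclic α-aryl enone that already holds every skeletal atom. The forward step must unmask one phenol in the presence of four acetals, which a fluoride-labile silyl ether allows.

17 ⇒ 15 + 16 + 11. The C4a–C4 and C4–C3 bonds are cut on either side of the carbonyl carbon, which becomes 16. This divides the molecule into two aromatic halves of similar size. The forward coupling must take up carbon monoxide before transmetalation and must tolerate acetals, a silyl ether and two alkenes.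

15 ⇒ 14 ⇒ 13. The O–Si bond and then the C–I bond are cut. 13 has a mirror plane through the hydroxyl and the prenyl group, so its two ortho carbons are equivalent and the prenyl, para to the oxygen, maps onto C6. The forward iodination must stop at one iodine and prefer the phenoxide ring to the alkene.

13 ⇒ 12 ⇒ 5. The C–O bond para to the prenyl group is cut by way of a C–B bond. That carbon is the only ring C–H of 5 without an ortho substituent, so ring A can come from the same intermediate as ring B. The forward C–H borylation must be sterically governed and leave the alkene alone.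

11 ⇒ 10 ⇒ 8. The C–B bond and then the enol C–O bond at the future C3 are cut back to a methyl ketone. The ketone carbon fixes the position of boron without any regiochemical choice. The forward enolisation can only occur at the methyl group.

8 ⇒ 7 ⇒ 5 + 6. The aryl–acyl bond (C1'–C3 of the target) is cut. The two free positions ortho to an acetal oxygen in 5 are equivalent. The forward lithiation must occur on the ring and not at the benzylic–allylic methylene.

5 ⇒ 4 ⇒ 2 + 3. The aryl–CH2 bond of the prenyl group is cut; this one bond serves both as C6–CH2 and as C3'–CH2 of the target. The carbon between two acetal oxygens is the most readily lithiated site of 2. The forward allylation must be SN2 and not SN2'.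

2 ⇒ 1. The two O–CH2 acetal bonds are cut, which leads to a commodity diphenol.

## Other disconnections considered

Alternative 1: The cut runs through ring B itself (C2'–C3', C4'–C5', C1'–C2'), so ring B would be built on a finished chromone.
- Forward step: irradiation of the dienyl diazoketone A1 would cause a Wolff rearrangement to a vinylketene. This would add to the siloxyalkyne A2, and four-electron opening of the cyclobutenone, six-electron closure and tautomerisation would give the resorcinol mono-silyl ether A3.
- In favour: the ring B pattern (2'-OH, 3'-prenyl, 4'-O-silyl) is written into the two components, so no aromatic substitution next to a prenyl group is needed. On ring B regiocontrol it is the equal of the chosen plan. It is better in that the 2'- and 4'-oxygens emerge differentiated, although the target does not need this.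
- Against: rings A and C, including the C6 prenyl problem, must be solved first and then extended by a three-carbon diazoketone arm. The photolysis would run on a strongly absorbing chromone bearing two alkenes open to carbene addition. A2 is a sensitive skipped enyne ynol ether with its own synthesis.
- Comparison: the chosen plan makes two bonds at one carbon under palladium catalysis with the prenyl groups as spectators, whereas this cascade passes through a ketene and a strained cyclobutenone next to the same groups. It is clearly longer, since it constructs a benzene ring that resorcinol supplies ready-made.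

Alternative 2: The cut removes both prenyl C–C bonds (C6–CH2 and C3'–CH2) and traces them to aryl 1,1-dimethylallyl ethers on O5 and O2'.
- Forward step: heating the bis-ether A4 would bring about two ortho-Claisen shifts and give A5.
- In favour: the other ortho positions (C4a and C1') are substituted, so each [3,3] shift has one possible terminus; in prenyl regiocontrol this is the equal of the symmetry argument of the chosen plan. It is better in two respects: no organometallic or oxidative step ever sees a prenyl group, and the 5- and 2'-hydroxyls emerge free, so only two acetals remain to be removed.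
- Against: A4 requires tertiary ethers on the two least reactive hydroxyls, the chelated 5-OH and the hindered 2'-OH (tertiary propargylation, then semi-hydrogenation over Pd/CaCO3 poisoned with Pb(OAc)2). Such ethers ionise easily, so loss of the allyl group and onward Cope migration toward C8 would compete with the desired shift. The unprenylated isoflavone core still has to be made.
- Comparison: the step count would be comparable, but the sequence is linear and the risk lies late, on the most advanced material. In the chosen plan the uncertain bond formation joins two fragments that are each cheap to remake.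

Alternative 3: The cut is the C4–C4a bond alone.
- Forward step: activation of the (Z)-3-aryloxy-2-arylacrylic acid A6 would acylate one of the two equivalent ortho carbons of its aryloxy ring and close ring C, giving A7, which is identical with 22.
- In favour: it uses the same symmetric ring A logic and the same phenol 13, so it is the equal of the chosen plan in regiocontrol. It is better in oxidation-state economy, since the isoflavone is reached directly and steps 10 and 11 would be unnecessary.
- Against: the acid is a vinylogous carbonate and a poor acylium precursor, so the activation must be forceful. It would take place in the presence of four acid-labile acetals and two nucleophilic alkenes. Only the Z isomer can close, and A6 needs several steps of its own (formylation of an arylacetate, enol activation, substitution by 13, saponification).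
- Comparison: the same bond is formed by a cationic mechanism here and under near-neutral palladium catalysis in the chosen plan. The two steps saved at the end are largely spent on preparing A6.

Key step: step 9

Remarks on the chemistry:
- "Prenyl" means 3-methylbut-2-en-1-yl throughout. The target is achiral, and 19 and 21 are carried as racemates because C3 becomes sp2 in step 11.
- Mapping check: the iodinated carbon of 14/15 becomes C4a, the phenol oxygen becomes O1, and the prenyl para to that oxygen ends at C6; no structural correction is needed.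
- Design change to the coupling partner: the ortho-iodophenol 14 is not coupled as such but as its triisopropylsilyl ether 15. A free phenoxide next to the aroylpalladium centre would invite aryl ester formation, and the hydroxy enone 18 would close ring C in an uncontrolled way under the basic coupling conditions.
- Route design: both rings are drawn from one intermediate, 5. The boron position of 11 is fixed by an enol triflate, not by a regioselective alkyne borylation.

## Route

Step 1
Reactants: 1 resorcinol
Product: 2 1,3-bis(methoxymethoxy)benzene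
Conditions: MOMCl (2.5 equiv), i-Pr2NEt (3 equiv), CH2Cl2, 0 °C → rt
Reagents that add atoms: chloromethyl methyl ether (MOMCl), COCCl
Why: Double O-alkylation of the phenols (Williamson-type acetal formation). The methoxymethyl ethers serve as ortho-directing groups for both lithiations and as the final protecting groups.

Step 2
Reactants: 2 1,3-bis(methoxymethoxy)benzene; 3 prenyl bromide
Product: 5 1,3-bis(methoxymethoxy)-2-(3-methylbut-2-en-1-yl)benzene, via 2,6-bis(methoxymethoxy)phenyllithium 4 (not isolated)
Conditions: n-BuLi (1.1 equiv), THF, 0 °C → rt; CuI (10 mol%), then 3, −78 °C → rt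
Reagents that add atoms: none
Why: Directed ortho-metalation occurs at the carbon between the two acetal oxygens, which coordinate the base cooperatively. Copper-catalysed allylation of the aryllithium then proceeds in the SN2 sense and gives the linear prenyl group.

Step 3
Reactants: 5 1,3-bis(methoxymethoxy)-2-(3-methylbut-2-en-1-yl)benzene; 6 N-methoxy-N-methylacetamide
Product: 8 1-[2,4-bis(methoxymethoxy)-3-(3-methylbut-2-en-1-yl)phenyl]ethan-1-one, via 2,4-bis(methoxymethoxy)-3-prenylphenyllithium 7 (not isolated)
Conditions: n-BuLi (1.2 equiv), TMEDA (1.2 equiv), THF, −78 → −20 °C; 6, −78 °C → rt; H2O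
Reagents that add atoms: none
Why: Directed ortho-metalation next to an acetal oxygen; the two available ring positions are equivalent by symmetry, so only one aryllithium can form. Weinreb ketone synthesis then stops at the methyl ketone because the chelated adduct does not collapse before the quench.

Step 4
Reactants: 8 1-[2,4-bis(methoxymethoxy)-3-(3-methylbut-2-en-1-yl)phenyl]ethan-1-one
Product: 10 1-[2,4-bis(methoxymethoxy)-3-(3-methylbut-2-en-1-yl)phenyl]ethenyl trifluoromethanesulfonate, via potassium enolate of the ketone 9 (not isolated)
Conditions: KN(SiMe3)2 (1.2 equiv), THF, −78 °C; PhNTf2 (1.2 equiv), −78 → 0 °C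
Reagents that add atoms: N-phenylbis(trifluoromethanesulfonimide) (PhNTf2), FC(F)(F)S(=O)(=O)N(c1ccccc1)S(=O)(=O)C(F)(F)F
Why: Enolisation is possible only at the methyl group, and O-sulfonylation of the enolate gives the enol triflate. This fixes the later boron position on the aryl-bearing carbon without any regiochemical choice.

Step 5
Reactants: 10 1-[2,4-bis(methoxymethoxy)-3-(3-methylbut-2-en-1-yl)phenyl]ethenyl trifluoromethanesulfonate
Product: 11 2-{1-[2,4-bis(methoxymethoxy)-3-(3-methylbut-2-en-1-yl)phenyl]ethenyl}-4,4,5,5-tetramethyl-1,3,2-dioxaborolane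
Conditions: B2pin2 (1.1 equiv), PdCl2(PPh3)2 (3 mol%), PPh3 (6 mol%), KOPh (1.5 equiv), toluene, 50 °C
Reagents that add atoms: bis(pinacolato)diboron (B2pin2), CC1(C)OB(OC1(C)C)B1OC(C)(C)C(C)(C)O1
Why: Miyaura borylation of an alkenyl triflate replaces the triflate by boron at the same carbon. The weak phenoxide base suppresses onward Suzuki coupling of the product with unreacted triflate.

Step 6
Reactants: 5 1,3-bis(methoxymethoxy)-2-(3-methylbut-2-en-1-yl)benzene
Product: 13 3,5-bis(methoxymethoxy)-4-(3-methylbut-2-en-1-yl)phenol, via arylboronic acid pinacol ester 12 (not isolated)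
Conditions: [Ir(OMe)(cod)]2 (1.5 mol%), 4,4'-di-tert-butyl-2,2'-bipyridine (3 mol%), B2pin2 (0.7 equiv), THF, 60 °C; then NaOH (aq), H2O2 (30%), 0 °C
Reagents that add atoms: hydrogen peroxide, OO
Why: Iridium-catalysed aromatic C–H borylation is governed by sterics and should select the only ring C–H without an ortho substituent, para to the prenyl group. Basic peroxide then converts the C–B bond into C–O at the same carbon and does not epoxidise an isolated alkene.

Step 7
Reactants: 13 3,5-bis(methoxymethoxy)-4-(3-methylbut-2-en-1-yl)phenol
Product: 14 2-iodo-3,5-bis(methoxymethoxy)-4-(3-methylbut-2-en-1-yl)phenol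
Conditions: I2 (1.0 equiv), NaHCO3, THF–H2O, 0 °C
Reagents that add atoms: iodine, II
Why: Electrophilic aromatic iodination of a phenoxide. The para position is blocked by the prenyl group and the two ortho carbons are equivalent, so one regioisomer is possible; the phenoxide ring is far more nucleophilic than the trisubstituted alkene.

Step 8
Reactants: 14 2-iodo-3,5-bis(methoxymethoxy)-4-(3-methylbut-2-en-1-yl)phenol
Product: 15 [2-iodo-3,5-bis(methoxymethoxy)-4-(3-methylbut-2-en-1-yl)phenoxy]tri(propan-2-yl)silane
Conditions: TIPSCl (1.3 equiv), imidazole (2.5 equiv), DMF, rt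
Reagents that add atoms: chlorotri(propan-2-yl)silane (TIPSCl), CC(C)[Si](Cl)(C(C)C)C(C)C
Why: O-Silylation with the silyl chloride avoids silyl triflates, which would attack the acetals. The bulky silyl ether is stable to hot carbonate and is removed by fluoride without touching the acetals.

Step 9
Reactants: 15 [2-iodo-3,5-bis(methoxymethoxy)-4-(3-methylbut-2-en-1-yl)phenoxy]tri(propan-2-yl)silane; 16 carbon monoxide; 11 2-{1-[2,4-bis(methoxymethoxy)-3-(3-methylbut-2-en-1-yl)phenyl]ethenyl}-4,4,5,5-tetramethyl-1,3,2-dioxaborolane
Product: 17 2-[2,4-bis(methoxymethoxy)-3-(3-methylbut-2-en-1-yl)phenyl]-1-[2,4-bis(methoxymethoxy)-3-(3-methylbut-2-en-1-yl)-6-(triisopropylsilyloxy)phenyl]prop-2-en-1-one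
Conditions: PdCl2(PPh3)2 (5 mol%), K2CO3 (3 equiv), H2O (3 equiv), CO (5 bar), anisole, 80 °C
Reagents that add atoms: none
Why: PdCl2(PPh3)2 is reduced in situ to zerovalent palladium, which adds oxidatively to the C–I bond of 15; migratory insertion of 16 gives an aroyl complex of divalent palladium, carbonate-assisted transmetalation with 11 follows, and reductive elimination releases 17 with the C4a–C4 and C4–C3 bonds formed. The closest known reaction type is the carbonylative Suzuki–Miyaura coupling of aryl iodides with alkenylboronates to aryl vinyl ketones. No ring is closed and no stereocenter is created; the product only places the silylated C8a oxygen and the =CH2 terminus for the later 6-endo-trig closure of ring C. The selectivity needed is carbon monoxide insertion before transmetalation: the arylpalladium intermediate is electron-rich and flanked by two ortho oxygen substituents, so it should transmetalate slowly and insert carbon monoxide readily, and the moderate pressure keeps it saturated with carbon monoxide. The silyl ether keeps a phenoxide away from the aroylpalladium centre, so no aryl ester can form, and it prevents conjugate addition to the new enone under the basic conditions. Regiochemistry is not at stake, because the iodide derives from the symmetric phenol 13 and the boron position was fixed by the enol triflate 10. The acetals, the silyl ether and both prenyl groups should be inert to the carbonate medium.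

Step 10
Reactants: 17 2-[2,4-bis(methoxymethoxy)-3-(3-methylbut-2-en-1-yl)phenyl]-1-[2,4-bis(methoxymethoxy)-3-(3-methylbut-2-en-1-yl)-6-(triisopropylsilyloxy)phenyl]prop-2-en-1-one
Product: 19 (±)-3-[2,4-bis(methoxymethoxy)-3-(3-methylbut-2-en-1-yl)phenyl]-5,7-bis(methoxymethoxy)-6-(3-methylbut-2-en-1-yl)chroman-4-one, via desilylated 2-hydroxyaryl enone 18 (not isolated)
Conditions: Bu4NF (1.1 equiv), THF, 0 °C → rt; H2O
Reagents that add atoms: none
Why: Fluoride cleaves the aryl silyl ether, and the phenoxide adds to the enone terminus in a 6-endo-trig oxa-Michael closure, the step by which 2'-hydroxy-α-methylene deoxybenzoins are known to give isoflavanones. The C3 stereocenter forms on protonation of the enolate without control, which is acceptable because it is removed in step 11.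

Step 11
Reactants: 19 (±)-3-[2,4-bis(methoxymethoxy)-3-(3-methylbut-2-en-1-yl)phenyl]-5,7-bis(methoxymethoxy)-6-(3-methylbut-2-en-1-yl)chroman-4-one
Product: 22 3-[2,4-bis(methoxymethoxy)-3-(3-methylbut-2-en-1-yl)phenyl]-5,7-bis(methoxymethoxy)-6-(3-methylbut-2-en-1-yl)-4H-chromen-4-one, via isoflavanone lithium enolate 20 (not isolated), via 3-(phenylselanyl)isoflavanone 21 (not isolated)
Conditions: LiN(SiMe3)2 (1.2 equiv), THF, −78 °C; PhSeBr (1.05 equiv), −78 °C; then H2O2 (30%), pyridine, CH2Cl2, 0 °C → rt
Reagents that add atoms: none
Why: α-Selenenylation of the ketone enolate at C3, then oxidation to the selenoxide and syn-elimination. The only β-hydrogens are on C2, so the C2=C3 bond must form, and the low-temperature sequence avoids hydride-abstracting oxidants that would attack the benzylic–allylic methylenes.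

Step 12
Reactants: 22 3-[2,4-bis(methoxymethoxy)-3-(3-methylbut-2-en-1-yl)phenyl]-5,7-bis(methoxymethoxy)-6-(3-methylbut-2-en-1-yl)-4H-chromen-4-one
Product: 23 3-[2,4-dihydroxy-3-(3-methylbut-2-en-1-yl)phenyl]-5,7-dihydroxy-6-(3-methylbut-2-en-1-yl)-4H-chromen-4-one
Conditions: HCl (3 M aq), MeOH, 40 °C
Reagents that add atoms: none
Why: Acid-catalysed acetal exchange with methanol removes the four methoxymethyl groups, the standard final deprotection of prenylated flavonoids. Mild temperature and dilute acid should keep the trisubstituted alkenes from being protonated.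

## Compound list

1 | resorcinol (benzene-1,3-diol) | Oc1cccc(O)c1 | starting material
2 | 1,3-bis(methoxymethoxy)benzene | COCOc1cccc(OCOC)c1 | intermediate
3 | prenyl bromide (1-bromo-3-methylbut-2-ene) | CC(C)=CCBr | starting material
4 | 2,6-bis(methoxymethoxy)phenyllithium | [Li]c1c(OCOC)cccc1OCOC | intermediate (not isolated)
5 | 1,3-bis(methoxymethoxy)-2-(3-methylbut-2-en-1-yl)benzene | COCOc1cccc(OCOC)c1CC=C(C)C | intermediate
6 | N-methoxy-N-methylacetamide | CC(=O)N(C)OC | starting material
7 | 2,4-bis(methoxymethoxy)-3-(3-methylbut-2-en-1-yl)phenyllithium | [Li]c1ccc(OCOC)c(CC=C(C)C)c1OCOC | intermediate (not isolated)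
8 | 1-[2,4-bis(methoxymethoxy)-3-(3-methylbut-2-en-1-yl)phenyl]ethan-1-one | CC(=O)c1ccc(OCOC)c(CC=C(C)C)c1OCOC | intermediate
9 | potassium 1-[2,4-bis(methoxymethoxy)-3-(3-methylbut-2-en-1-yl)phenyl]ethen-1-olate | [K+].[O-]C(=C)c1ccc(OCOC)c(CC=C(C)C)c1OCOC | intermediate (not isolated)
10 | 1-[2,4-bis(methoxymethoxy)-3-(3-methylbut-2-en-1-yl)phenyl]ethenyl trifluoromethanesulfonate | C=C(OS(=O)(=O)C(F)(F)F)c1ccc(OCOC)c(CC=C(C)C)c1OCOC | intermediate
11 | 2-{1-[2,4-bis(methoxymethoxy)-3-(3-methylbut-2-en-1-yl)phenyl]ethenyl}-4,4,5,5-tetramethyl-1,3,2-dioxaborolane | C=C(B1OC(C)(C)C(C)(C)O1)c1ccc(OCOC)c(CC=C(C)C)c1OCOC | intermediate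
12 | 2-[3,5-bis(methoxymethoxy)-4-(3-methylbut-2-en-1-yl)phenyl]-4,4,5,5-tetramethyl-1,3,2-dioxaborolane | COCOc1cc(B2OC(C)(C)C(C)(C)O2)cc(OCOC)c1CC=C(C)C | intermediate (not isolated)
13 | 3,5-bis(methoxymethoxy)-4-(3-methylbut-2-en-1-yl)phenol | Oc1cc(OCOC)c(CC=C(C)C)c(OCOC)c1 | intermediate
14 | 2-iodo-3,5-bis(methoxymethoxy)-4-(3-methylbut-2-en-1-yl)phenol | Oc1cc(OCOC)c(CC=C(C)C)c(OCOC)c1I | intermediate
15 | [2-iodo-3,5-bis(methoxymethoxy)-4-(3-methylbut-2-en-1-yl)phenoxy]tri(propan-2-yl)silane | CC(C)[Si](Oc1cc(OCOC)c(CC=C(C)C)c(OCOC)c1I)(C(C)C)C(C)C | intermediate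
16 | carbon monoxide | [C-]#[O+] | starting material
17 | 2-[2,4-bis(methoxymethoxy)-3-(3-methylbut-2-en-1-yl)phenyl]-1-[2,4-bis(methoxymethoxy)-3-(3-methylbut-2-en-1-yl)-6-(triisopropylsilyloxy)phenyl]prop-2-en-1-one | C=C(c1ccc(OCOC)c(CC=C(C)C)c1OCOC)C(=O)c1c(O[Si](C(C)C)(C(C)C)C(C)C)cc(OCOC)c(CC=C(C)C)c1OCOC | intermediate
18 | 2-[2,4-bis(methoxymethoxy)-3-(3-methylbut-2-en-1-yl)phenyl]-1-[6-hydroxy-2,4-bis(methoxymethoxy)-3-(3-methylbut-2-en-1-yl)phenyl]prop-2-en-1-one | C=C(c1ccc(OCOC)c(CC=C(C)C)c1OCOC)C(=O)c1c(O)cc(OCOC)c(CC=C(C)C)c1OCOC | intermediate (not isolated)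
19 | (±)-3-[2,4-bis(methoxymethoxy)-3-(3-methylbut-2-en-1-yl)phenyl]-5,7-bis(methoxymethoxy)-6-(3-methylbut-2-en-1-yl)chroman-4-one (racemic at C3) | O=C1C(c2ccc(OCOC)c(CC=C(C)C)c2OCOC)COc2cc(OCOC)c(CC=C(C)C)c(OCOC)c12 | intermediate
20 | lithium enolate of 19 (lithium 2H-chromen-4-olate) | [Li]OC1=C(c2ccc(OCOC)c(CC=C(C)C)c2OCOC)COc2cc(OCOC)c(CC=C(C)C)c(OCOC)c12 | intermediate (not isolated)
21 | (±)-3-[2,4-bis(methoxymethoxy)-3-(3-methylbut-2-en-1-yl)phenyl]-5,7-bis(methoxymethoxy)-6-(3-methylbut-2-en-1-yl)-3-(phenylselanyl)chroman-4-one (racemic at C3) | O=C1C([Se]c2ccccc2)(c2ccc(OCOC)c(CC=C(C)C)c2OCOC)COc2cc(OCOC)c(CC=C(C)C)c(OCOC)c12 | intermediate (not isolated)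
22 | 3-[2,4-bis(methoxymethoxy)-3-(3-methylbut-2-en-1-yl)phenyl]-5,7-bis(methoxymethoxy)-6-(3-methylbut-2-en-1-yl)-4H-chromen-4-one | O=c1c(-c2ccc(OCOC)c(CC=C(C)C)c2OCOC)coc2cc(OCOC)c(CC=C(C)C)c(OCOC)c12 | intermediate
23 | 3-[2,4-dihydroxy-3-(3-methylbut-2-en-1-yl)phenyl]-5,7-dihydroxy-6-(3-methylbut-2-en-1-yl)-4H-chromen-4-one | CC(C)=CCc1c(O)ccc(-c2coc3cc(O)c(CC=C(C)C)c(O)c3c2=O)c1O | target

## Step count and least certain steps

Total step count: 12. Longest linear sequence: 9 steps (steps 1 and 2, then either 3, 4, 5 or 6, 7, 8, then 9, 10, 11, 12).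

**Step 9 (key step).**
- Risk: coupling without uptake of carbon monoxide, protodeboronation of the hindered α-arylvinylboronate, and slow transmetalation to the crowded aroylpalladium complex, which would let water capture the acyl group. Both partners are sterically loaded and the boronate is a pinacol ester. Partial loss of the silyl group would lead to early ring closure; this would be harmless, since it leads on to 19.
- Fallback: it sets out from 15 and 10 and returns at 17. Iodine–magnesium exchange on 15 (i-PrMgCl·LiCl, THF, −20 °C) and formylation with DMF would give 2,4-bis(methoxymethoxy)-3-(3-methylbut-2-en-1-yl)-6-(triisopropylsilyloxy)benzaldehyde F1. Nozaki–Hiyama–Kishi coupling of F1 with 10 (CrCl2, NiCl2 cat., DMF, rt) would give the racemic allylic alcohol 2-[2,4-bis(methoxymethoxy)-3-(3-methylbut-2-en-1-yl)phenyl]-1-[2,4-bis(methoxymethoxy)-3-(3-methylbut-2-en-1-yl)-6-(triisopropylsilyloxy)phenyl]prop-2-en-1-ol F2. Oxidation of F2 with MnO2 in CH2Cl2 would give 17. The carbonyl carbon then comes from DMF and the C4–C3 bond from a carbonyl addition.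

**Step 3.**
- Risk: deprotonation at the benzylic–allylic methylene of the prenyl group, which both acetal oxygens can also direct, in competition with ring lithiation; and enolisation of the amide by the aryllithium, which would return 5.
- Fallback: it sets out from 5 and returns at 8. Bromination of the activated ring (N-bromosuccinimide, MeCN, −20 → 0 °C) would give 1-bromo-2,4-bis(methoxymethoxy)-3-(3-methylbut-2-en-1-yl)benzene F3. Bromine–lithium exchange (n-BuLi, THF, −78 °C) would produce 7 without a deprotonation step, and 7 would be acylated with 6 as before.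

**Step 6.**
- Risk: hydroboration or isomerisation of the trisubstituted alkene by iridium boryl hydride species, incomplete site control of the C–H borylation, and over-oxidation of the very electron-rich phenol in the peroxide stage.
- Fallback: it sets out from 3 and returns at 13. Commercial phloroglucinol F4 would be doubly protected in a statistical reaction (MOMCl, i-Pr2NEt) to 3,5-bis(methoxymethoxy)phenol F5 and silylated (TIPSCl, imidazole) to [3,5-bis(methoxymethoxy)phenoxy]triisopropylsilane F6. Lithiation between the two acetal oxygens (n-BuLi, THF, 0 °C) and allylation with 3 (CuI cat.) would give [3,5-bis(methoxymethoxy)-4-(3-methylbut-2-en-1-yl)phenoxy]triisopropylsilane F7. Bu4NF would then release 13.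

**Step 11.**
- Risk: opening of ring C by β-elimination of the aryloxide from the enolate, addition of the selenium electrophile to the prenyl alkenes, and epoxidation of these alkenes by peroxyseleninic species in the oxidation stage.
- Fallback: it sets out from 19 and returns at 22 by a Saegusa–Ito oxidation. LiN(SiMe3)2 and Me3SiCl (THF, −78 °C) would give the enol ether 3-[2,4-bis(methoxymethoxy)-3-(3-methylbut-2-en-1-yl)phenyl]-5,7-bis(methoxymethoxy)-6-(3-methylbut-2-en-1-yl)-4-(trimethylsilyloxy)-2H-chromene F8. Pd(OAc)2 in MeCN at rt would then give 22 with no peroxide or selenium present.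

**Step 12.**
- Risk: acid-catalysed addition of the freed ortho phenols to the prenyl double bonds (chroman formation) or hydration of these double bonds while the last acetals are still being cleaved.
- Fallback: it sets out from 22 and returns at 23 without protic acid. Me3SiOTf and 2,2'-bipyridyl (MeCN, 0 °C → rt) would exchange each aryl methoxymethyl ether for a silyl ether, giving 3-[3-(3-methylbut-2-en-1-yl)-2,4-bis(trimethylsilyloxy)phenyl]-6-(3-methylbut-2-en-1-yl)-5,7-bis(trimethylsilyloxy)-4H-chromen-4-one F9. Water would hydrolyse F9 to 23.

## Further compounds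

F1 | step 9 | 2,4-bis(methoxymethoxy)-3-(3-methylbut-2-en-1-yl)-6-(triisopropylsilyloxy)benzaldehyde | O=Cc1c(O[Si](C(C)C)(C(C)C)C(C)C)cc(OCOC)c(CC=C(C)C)c1OCOC
F2 | step 9 | (±)-2-[2,4-bis(methoxymethoxy)-3-(3-methylbut-2-en-1-yl)phenyl]-1-[2,4-bis(methoxymethoxy)-3-(3-methylbut-2-en-1-yl)-6-(triisopropylsilyloxy)phenyl]prop-2-en-1-ol | C=C(c1ccc(OCOC)c(CC=C(C)C)c1OCOC)C(O)c1c(O[Si](C(C)C)(C(C)C)C(C)C)cc(OCOC)c(CC=C(C)C)c1OCOC
F3 | step 3 | 1-bromo-2,4-bis(methoxymethoxy)-3-(3-methylbut-2-en-1-yl)benzene | Brc1ccc(OCOC)c(CC=C(C)C)c1OCOC
F4 | step 6 | phloroglucinol (benzene-1,3,5-triol) | Oc1cc(O)cc(O)c1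
F5 | step 6 | 3,5-bis(methoxymethoxy)phenol | Oc1cc(OCOC)cc(OCOC)c1
F6 | step 6 | [3,5-bis(methoxymethoxy)phenoxy]triisopropylsilane | CC(C)[Si](Oc1cc(OCOC)cc(OCOC)c1)(C(C)C)C(C)C
F7 | step 6 | [3,5-bis(methoxymethoxy)-4-(3-methylbut-2-en-1-yl)phenoxy]triisopropylsilane | CC(C)[Si](Oc1cc(OCOC)c(CC=C(C)C)c(OCOC)c1)(C(C)C)C(C)C
F8 | step 11 | 3-[2,4-bis(methoxymethoxy)-3-(3-methylbut-2-en-1-yl)phenyl]-5,7-bis(methoxymethoxy)-6-(3-methylbut-2-en-1-yl)-4-(trimethylsilyloxy)-2H-chromene | C[Si](C)(C)OC1=C(c2ccc(OCOC)c(CC=C(C)C)c2OCOC)COc2cc(OCOC)c(CC=C(C)C)c(OCOC)c12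
F9 | step 12 | 3-[3-(3-methylbut-2-en-1-yl)-2,4-bis(trimethylsilyloxy)phenyl]-6-(3-methylbut-2-en-1-yl)-5,7-bis(trimethylsilyloxy)-4H-chromen-4-one | CC(C)=CCc1c(O[Si](C)(C)C)ccc(-c2coc3cc(O[Si](C)(C)C)c(CC=C(C)C)c(O[Si](C)(C)C)c3c2=O)c1O[Si](C)(C)C
A1 | alternative 1 | (E)-4-[5,7-bis(methoxymethoxy)-6-(3-methylbut-2-en-1-yl)-4-oxo-4H-chromen-3-yl]-1-diazobut-3-en-2-one | [N-]=[N+]=CC(=O)/C=C/c1coc2cc(OCOC)c(CC=C(C)C)c(OCOC)c2c1=O
A2 | alternative 1 | triisopropyl[(5-methylhex-4-en-1-yn-1-yl)oxy]silane | CC(C)=CCC#CO[Si](C(C)C)(C(C)C)C(C)C
A3 | alternative 1 | 3-[2-hydroxy-3-(3-methylbut-2-en-1-yl)-4-(triisopropylsilyloxy)phenyl]-5,7-bis(methoxymethoxy)-6-(3-methylbut-2-en-1-yl)-4H-chromen-4-one | O=c1c(-c2ccc(O[Si](C(C)C)(C(C)C)C(C)C)c(CC=C(C)C)c2O)coc2cc(OCOC)c(CC=C(C)C)c(OCOC)c12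
A4 | alternative 2 | 7-(methoxymethoxy)-3-[4-(methoxymethoxy)-2-(2-methylbut-3-en-2-yloxy)phenyl]-5-(2-methylbut-3-en-2-yloxy)-4H-chromen-4-one | O=c1c(-c2ccc(OCOC)cc2OC(C)(C)C=C)coc2cc(OCOC)cc(OC(C)(C)C=C)c12
A5 | alternative 2 | 5-hydroxy-3-[2-hydroxy-4-(methoxymethoxy)-3-(3-methylbut-2-en-1-yl)phenyl]-7-(methoxymethoxy)-6-(3-methylbut-2-en-1-yl)-4H-chromen-4-one | O=c1c(-c2ccc(OCOC)c(CC=C(C)C)c2O)coc2cc(OCOC)c(CC=C(C)C)c(O)c12
A6 | alternative 3 | (Z)-3-[3,5-bis(methoxymethoxy)-4-(3-methylbut-2-en-1-yl)phenoxy]-2-[2,4-bis(methoxymethoxy)-3-(3-methylbut-2-en-1-yl)phenyl]prop-2-enoic acid | OC(=O)/C(=C\Oc1cc(OCOC)c(CC=C(C)C)c(OCOC)c1)c1ccc(OCOC)c(CC=C(C)C)c1OCOC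
A7 | alternative 3 | 3-[2,4-bis(methoxymethoxy)-3-(3-methylbut-2-en-1-yl)phenyl]-5,7-bis(methoxymethoxy)-6-(3-methylbut-2-en-1-yl)-4H-chromen-4-one (identical with 22) | O=c1c(-c2ccc(OCOC)c(CC=C(C)C)c2OCOC)coc2cc(OCOC)c(CC=C(C)C)c(OCOC)c12
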